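**Numbering used throughout:** 1 3,4,5-trimethoxyphenol; 2 magnesium salt of its ortho-hydroxymethyl derivative; 3 6-hydroxy-2,3,4-trimethoxybenzaldehyde; 4 methyltriphenylphosphonium bromide; 5 potassium phenoxide of 3; 6 3,4,5-trimethoxy-2-vinylphenol; 7 ferulic acid; 8 benzyl 4-O-benzylferulate; 9 4-O-benzylconiferyl alcohol; 10 its methyl carbonate; 11 lithium phenoxide of 6; 12 the (S)-diene ether (metathesis precursor); 13 the (S)-2H-chromene; 14 its C4 hydroperoxide; 15 the (2S)-flavan-4-ol; 16 O-benzyl agecorynin E; 17 agecorynin E.

## Analysis of the target

Agecorynin E (17) is a flavanone: ring A is fused to a dihydropyranone ring C, ring B (4-hydroxy-3-methoxyphenyl) sits on C2, three adjacent methoxy groups occupy C5, C6 and C7, and C8 carries the only hydrogen of ring A. C2 is the single stereocentre and is S, so the problem is one of absolute control with no relative stereochemistry to help. That centre is fragile. The C2–O1 bond is benzylic to a ring with a para oxygen and lies β to the C4 carbonyl, so base opens ring C by retro-oxa-Michael reaction to an achiral 2'-hydroxychalcone, and acid can ionise the bond; the free para phenol of ring B makes both easier. The C5 methoxy group is peri to the carbonyl and is lost to chelating Lewis acids, and ring A is electron-rich enough to be attacked at C8 by electrophiles. The difficulty is therefore to create one labile centre in high enantiomeric purity and afterwards to avoid base, strong acid and any reaction that makes or breaks a bond at C2. The plan rests on one structural fact: C3 and C4 are the only ring C atoms between C2 and the ring A carbon C4a. If these two are joined last, as an alkene made from a vinyl group on C2 and a vinyl group on C4a, ring C closes without touching the C2–O1 centre. Because C4 is benzylic to ring A, Markovnikov hydration of that alkene then puts the oxygen where the ketone belongs.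

## Retrosynthetic reasoning

17 to 16. The last bond cut is the O–benzyl bond of the ring B phenol. The phenol has to be masked through the whole route, since a second phenoxide would compete in the etherification and a free guaiacol would not survive the oxidation. A benzyl ether is chosen because it is the one common mask that comes off under neutral, base-free conditions, which the finished flavanone requires.

16 to 15 to 13. The C4 carbonyl is taken back to the secondary alcohol 15 and this to the C3=C4 alkene of chromene 13. The C4–O bond is cut here because a hydrogen-atom-transfer hydration of 13 must place its radical, and so the oxygen, at C4, the position stabilised by ring A. C4 becomes a stereocentre in 15 only transiently, so no selectivity is asked of the hydration beyond regiochemistry. Hydroperoxide 14 is the species first formed and is reduced in the same flask.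

13 to 12. This is the central disconnection: the C3=C4 double bond is cut by ring-closing metathesis, which leads back to diene 12 with one vinyl group on C2 and one on C4a. It is the only ring C bond whose formation involves neither C2 nor O1. Cutting O1–C2 or C2–C3 in the ring-forming step would make ring closure and stereocontrol the same event; cutting C3–C4 separates them. The forward reaction has only to join two terminal alkenes into an unstrained six-membered ring under neutral conditions.

12 to 6 and 10. The C2–O1 bond is cut next, now in an acyclic setting. Forward, lithium phenoxide 11 (from 6) attacks the aryl-bearing terminus of the allyl unit released from linear carbonate 10 under iridium–phosphoramidite catalysis. This one step makes the ether, sets C2 and leaves the vinyl group that will become C3. The gain is that both fragments are achiral and flat, and the only asymmetric step is a catalytic reaction with a well-understood facial model.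

6 to 3 to 1. The ring A vinyl group is cut at its C=C bond (Wittig methylenation of aldehyde 3 with phosphonium salt 4, through phenoxide 5), and the formyl carbon is then cut from the ring (magnesium-mediated ortho-formylation of 1 through 2). Phenol 1 is symmetric, with two equivalent ortho positions and a blocked para position, so the 5,6,7-trimethoxy pattern follows without any regiochemical question.

10 to 9 to 8 to 7. The carbonate is cut at its acyl–oxygen bond to allylic alcohol 9, which comes from ester 8 by hydride reduction, and 8 from ferulic acid 7 by benzylation of both acidic sites. Ferulic acid already holds the ring B oxygenation and the E three-carbon chain, so no carbon–carbon bond has to be made on this side.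

## Alternatives that were turned down

Alternative 1: Ring C is cut at O1–C2 and at C4–C4a, which leads back to phenol 1 and the β-lactone A1. In the forward step 1, as its caesium salt, would open A1 at the benzylic carbon with inversion. The carboxylate set free would then be activated in the same flask with an acid anhydride and would acylate C4a, giving the pivalate-protected flavanone A2.
- For: two ring bonds and the correct oxidation level at C4 arrive in one operation. On step economy this is clearly stronger than the chosen route, which needs three steps after ring closure.
- Against: a phenoxide is a hard nucleophile and β-lactones offer it the acyl carbon as well as the alkyl carbon. The benzylic C–O bond of A1, even with the pivalate tempering ring B, can ionise, and any cationic character costs the inversion. A1 itself requires an asymmetric ketene–aldehyde cycloaddition. The acylation is run in acid. The pivalate of A2 can only be removed with base or a nucleophile, exactly the conditions that open ring C and racemise C2.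
- Comparison: the chosen route is longer but sets C2 by catalyst control and keeps every later step neutral, including the final deprotection.

Alternative 2: Ring C is cut at C2–C3 and C4–C4a. A chiral acid would ionise the diaryl acetal A3 to an O-aryl oxocarbenium ion at C2, ethyl vinyl ether A4 would add through its CH2 terminus, and the new cation at C4 would be trapped by C4a to give the 2,4-cis 4-ethoxychroman A5.
- For: it is the most convergent of the four. It forms two carbon–carbon bonds, the ring and the stereocentre in one catalytic step, and on bonds per step it is stronger than the chosen route.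
- Against: the enantio-determining event is attack on a planar, highly stabilised cation held only by ion pairing. With an electron-rich aryl group on C2 that pair is loose and a stepwise, reversible pathway is open, so selectivity is hard to predict. One equivalent of phenol 1 is discarded, and it and ring A are competent Friedel–Crafts partners for the cation. Both C2 and C4 of A5 are benzylic ethers of electron-rich rings, so the acid needed to turn the C4 ethoxy group into a ketone can also epimerise C2.
- Comparison: the chosen route gives up the one-step annulation for a stereo-defining step that runs on a neutral, well-defined metal allyl, and it does not require acid at any later stage.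

Alternative 3: Ring C is cut at O1–C8a. The bromo carbinol A6, with C2 already set as a secondary alcohol and C4 as a silyl ether, would be closed by palladium-catalysed aryl ether formation under a bulky biaryl phosphine and a carbonate base, to give the silyl-protected flavanol A7.
- For: the carbinol C–O bond is never broken, so C2 is carried with retention. On this point it is as strong as the chosen route, and the carbinol can come from a dependable asymmetric reduction or aldol.
- Against: the aryl bromide is very electron-rich and flanked by a substituent, so oxidative addition is slow. The palladium alkoxide of a secondary benzylic alcohol can undergo β-hydride elimination to the ketone, which destroys C2. A6 needs a fully substituted bromoarene and a differentiated 1,3-diol whose second centre is made only to be oxidised away. Hot carbonate base is involved.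
- Comparison: the number of steps after ring closure is the same as in the chosen route (three), but the fragment synthesis is longer. The chosen route needs only one stereocentre and a ring closure that tolerates the substitution pattern.

Key step: step 7

Assumption: the (Sa,Sc,Sc) antipode of the phosphoramidite is taken to be the one that sends the phenoxide to the face giving the S ether; if the facial sense is the reverse, the mirror-image ligand is used and nothing else changes.

## Route

Step 1
Reactants: 1 3,4,5-trimethoxyphenol
Product: 3 6-hydroxy-2,3,4-trimethoxybenzaldehyde, via ortho-hydroxymethyl magnesium phenoxide 2 (not isolated)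
Conditions: MgCl2, Et3N, (CH2O)n, MeCN, reflux; then 1 M HCl
Reagents that add atoms: paraformaldehyde (source of formaldehyde), C=O
Why: Magnesium-mediated ortho-formylation (Casnati–Skattebøl): the magnesium phenoxide delivers formaldehyde to the ortho carbon and intermediate 2 is oxidised by hydride transfer to a second formaldehyde; the two ortho positions of 1 are equivalent and the para position is blocked, so only one aldehyde can form.

Step 2
Reactants: 3 6-hydroxy-2,3,4-trimethoxybenzaldehyde; 4 methyltriphenylphosphonium bromide
Product: 6 3,4,5-trimethoxy-2-vinylphenol, via potassium phenoxide of the aldehyde 5 (not isolated)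
Conditions: 4 (2.2 equiv), KOtBu (3.3 equiv), THF, 0 °C; then 3, 0 °C → rt; then sat. aq. NH4Cl
Reagents that add atoms: methyltriphenylphosphonium bromide (4), [Br-].C[P+](c1ccccc1)(c1ccccc1)c1ccccc1
Why: Wittig methylenation with a non-stabilised ylide; the extra base first turns the phenol into phenoxide 5, which slows but should not stop addition to the aldehyde, and the mild work-up returns the vinylphenol, which is used at once because electron-rich 2-vinylphenols oligomerise on standing.

Step 3
Reactants: 7 ferulic acid, (E)-3-(4-hydroxy-3-methoxyphenyl)prop-2-enoic acid
Product: 8 benzyl (E)-3-[4-(benzyloxy)-3-methoxyphenyl]prop-2-enoate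
Conditions: BnBr (2.3 equiv), K2CO3, DMF, 60 °C
Reagents that add atoms: benzyl bromide, BrCc1ccccc1
Why: Williamson alkylation of the phenoxide and of the carboxylate with one reagent; the ester half is removed in step 4, so no separate esterification is needed.

Step 4
Reactants: 8 benzyl (E)-3-[4-(benzyloxy)-3-methoxyphenyl]prop-2-enoate
Product: 9 (E)-3-[4-(benzyloxy)-3-methoxyphenyl]prop-2-en-1-ol
Conditions: i-Bu2AlH (2.5 equiv), CH2Cl2, −78 → 0 °C; then aq. potassium sodium tartrate
Reagents that add atoms: none
Why: 1,2-Reduction of the α,β-unsaturated ester to the allylic alcohol by i-Bu2AlH at low temperature leaves the E alkene and the aryl benzyl ether untouched; the ester benzyl group leaves as its alcohol and is separated.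

Step 5
Reactants: 9 (E)-3-[4-(benzyloxy)-3-methoxyphenyl]prop-2-en-1-ol
Product: 10 (E)-3-[4-(benzyloxy)-3-methoxyphenyl]prop-2-en-1-yl methyl carbonate
Conditions: ClCO2Me, pyridine, CH2Cl2, 0 °C
Reagents that add atoms: methyl chloroformate, COC(=O)Cl
Why: Acylation of a primary allylic alcohol with a chloroformate; the methyl carbonate is the leaving group that the iridium catalyst ionises in step 6, and the base-buffered conditions avoid ionising the electron-rich cinnamyl system.

Step 6
Reactants: 6 3,4,5-trimethoxy-2-vinylphenol; 10 (E)-3-[4-(benzyloxy)-3-methoxyphenyl]prop-2-en-1-yl methyl carbonate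
Product: 12 (S)-1-[4-(benzyloxy)-3-methoxyphenyl]allyl 3,4,5-trimethoxy-2-vinylphenyl ether, via lithium vinylphenoxide 11 (not isolated)
Conditions: 6, n-BuLi, THF, 0 °C; then 10, [Ir(cod)Cl]2 (2 mol%), (Sa,Sc,Sc)-O,O'-(1,1'-binaphthalene-2,2'-diyl) N,N-bis(1-phenylethyl)phosphoramidite (4 mol%, catalyst pre-activated with n-PrNH2), THF, rt
Reagents that add atoms: none
Why: Iridium-catalysed enantioselective allylic etherification of a phenoxide with a linear cinnamyl-type carbonate: the cyclometallated iridium phosphoramidite ionises 10 to an allyl complex and phenoxide 11 attacks the aryl-bearing terminus anti to the metal, so the branched ether forms and the ligand fixes C2 as S. The electron-rich phenoxide is a poor leaving group, and together with a short reaction time this limits re-ionisation of the product.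

Step 7
Reactants: 12 (S)-1-[4-(benzyloxy)-3-methoxyphenyl]allyl 3,4,5-trimethoxy-2-vinylphenyl ether
Product: 13 (S)-2-[4-(benzyloxy)-3-methoxyphenyl]-5,6,7-trimethoxy-2H-chromene
Conditions: (H2IMes)(PCy3)Cl2Ru=CHPh (5 mol%), 1,4-benzoquinone (10 mol%), CH2Cl2 (5 mM, degassed), 40 °C, dark
Reagents that add atoms: none
Why: The ruthenium alkylidene adds to the less hindered allylic vinyl group, and the new alkylidene at C3 closes a ruthenacyclobutane with the ring A vinyl group; cycloreversion releases ethylene and the C3=C4 bond. This is ring-closing olefin metathesis of an allyl 2-vinylphenyl ether, the established entry to 2H-chromenes. Ring C closes as an unstrained six-membered ring whose new cis alkene is conjugated with ring A, and loss of ethylene makes the closure irreversible. No stereocentre is formed: C2 was set in step 6 and none of its four bonds takes part, so its configuration should be carried through unchanged. The step needs chemoselectivity for metathesis over three side paths: double-bond migration by ruthenium hydrides, intermolecular metathesis, and ionisation or photochemical electrocyclic opening of the doubly activated C2–O1 bond. High dilution and the six-membered ring favour closure, 1,4-benzoquinone scavenges hydrides, and neutral acid-free solvent, mild heating and exclusion of light protect the C2–O1 bond in 12 and 13. The two ortho substituents beside the ring A vinyl group slow loading of ruthenium there, which is why initiation is expected at the other alkene.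

Step 8
Reactants: 13 (S)-2-[4-(benzyloxy)-3-methoxyphenyl]-5,6,7-trimethoxy-2H-chromene
Product: 15 (2S)-2-[4-(benzyloxy)-3-methoxyphenyl]-5,6,7-trimethoxychroman-4-ol (both C4 epimers), via flavan C4 hydroperoxide 14 (not isolated)
Conditions: Co(acac)2 (20 mol%), PhSiH3, O2 (1 atm), THF, 0 °C → rt, dark; then PPh3
Reagents that add atoms: dioxygen, O=O
Why: Mukaiyama hydration by hydrogen-atom transfer: a cobalt hydride gives a hydrogen atom to C3, the radical forms at C4 where ring A stabilises it, O2 traps it and peroxide 14 is reduced by PPh3 to the alcohol. C2 is not involved, and the C4 configuration does not matter because step 9 removes it.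

Step 9
Reactants: 15 (2S)-2-[4-(benzyloxy)-3-methoxyphenyl]-5,6,7-trimethoxychroman-4-ol
Product: 16 (S)-2-[4-(benzyloxy)-3-methoxyphenyl]-5,6,7-trimethoxychroman-4-one
Conditions: Dess–Martin periodinane, pyridine, CH2Cl2, 0 °C → rt
Reagents that add atoms: none
Why: Dess–Martin oxidation of a secondary benzylic alcohol to the aryl ketone; the pyridine buffer keeps the medium free of acid that could ionise C4 and is too weak a base to enolise C3, so both C4 epimers should converge on one ketone with C2 intact.

Step 10
Reactants: 16 (S)-2-[4-(benzyloxy)-3-methoxyphenyl]-5,6,7-trimethoxychroman-4-one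
Product: 17 agecorynin E, (S)-2-(4-hydroxy-3-methoxyphenyl)-5,6,7-trimethoxychroman-4-one
Conditions: H2 (1 atm), 10% Pd/C, EtOAc, rt
Reagents that add atoms: none
Why: Hydrogenolysis of the aryl benzyl ether over Pd/C in a neutral aprotic solvent frees the phenol without base, which would open ring C by retro-oxa-Michael reaction; the reaction is stopped after one equivalent of hydrogen to spare the C2–O1 bond and the ketone, and the product is isolated without basic washing.

## Compound list

1 | 3,4,5-trimethoxyphenol | COc1cc(O)cc(OC)c1OC | starting material
2 | chloromagnesium 2-(hydroxymethyl)-3,4,5-trimethoxyphenoxide | COc1cc([O-])c(CO)c(OC)c1OC.[Mg+2].[Cl-] | intermediate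
3 | 6-hydroxy-2,3,4-trimethoxybenzaldehyde | COc1cc(O)c(C=O)c(OC)c1OC | intermediate
4 | methyltriphenylphosphonium bromide | [Br-].C[P+](c1ccccc1)(c1ccccc1)c1ccccc1 | starting material
5 | potassium 2-formyl-3,4,5-trimethoxyphenoxide | COc1cc([O-])c(C=O)c(OC)c1OC.[K+] | intermediate
6 | 3,4,5-trimethoxy-2-vinylphenol | COc1cc(O)c(C=C)c(OC)c1OC | intermediate
7 | ferulic acid, (E)-3-(4-hydroxy-3-methoxyphenyl)prop-2-enoic acid | COc1cc(/C=C/C(=O)O)ccc1O | starting material
8 | benzyl (E)-3-[4-(benzyloxy)-3-methoxyphenyl]prop-2-enoate | COc1cc(/C=C/C(=O)OCc2ccccc2)ccc1OCc1ccccc1 | intermediate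
9 | (E)-3-[4-(benzyloxy)-3-methoxyphenyl]prop-2-en-1-ol | COc1cc(/C=C/CO)ccc1OCc1ccccc1 | intermediate
10 | (E)-3-[4-(benzyloxy)-3-methoxyphenyl]prop-2-en-1-yl methyl carbonate | COc1cc(/C=C/COC(=O)OC)ccc1OCc1ccccc1 | intermediate
11 | lithium 3,4,5-trimethoxy-2-vinylphenoxide | COc1cc([O-])c(C=C)c(OC)c1OC.[Li+] | intermediate
12 | (S)-1-[4-(benzyloxy)-3-methoxyphenyl]allyl 3,4,5-trimethoxy-2-vinylphenyl ether | C=C[C@H](Oc1cc(OC)c(OC)c(OC)c1C=C)c1ccc(OCc2ccccc2)c(OC)c1 | intermediate
13 | (S)-2-[4-(benzyloxy)-3-methoxyphenyl]-5,6,7-trimethoxy-2H-chromene | COc1cc([C@@H]2C=Cc3c(cc(OC)c(OC)c3OC)O2)ccc1OCc1ccccc1 | intermediate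
14 | (2S)-2-[4-(benzyloxy)-3-methoxyphenyl]-4-hydroperoxy-5,6,7-trimethoxychromane (both C4 epimers) | COc1cc([C@@H]2CC(OO)c3c(cc(OC)c(OC)c3OC)O2)ccc1OCc1ccccc1 | intermediate
15 | (2S)-2-[4-(benzyloxy)-3-methoxyphenyl]-5,6,7-trimethoxychroman-4-ol (both C4 epimers) | COc1cc([C@@H]2CC(O)c3c(cc(OC)c(OC)c3OC)O2)ccc1OCc1ccccc1 | intermediate
16 | (S)-2-[4-(benzyloxy)-3-methoxyphenyl]-5,6,7-trimethoxychroman-4-one | COc1cc([C@@H]2CC(=O)c3c(cc(OC)c(OC)c3OC)O2)ccc1OCc1ccccc1 | intermediate
17 | agecorynin E, (S)-2-(4-hydroxy-3-methoxyphenyl)-5,6,7-trimethoxychroman-4-one | COc1cc([C@@H]2CC(=O)c3c(cc(OC)c(OC)c3OC)O2)ccc1O | target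

## Step count and risks

Total step count: 10. Longest linear sequence: 8 steps (7 → 8 → 9 → 10 → 12 → 13 → 15 → 16 → 17; steps 3 to 10). The ring A branch (steps 1 and 2) joins at step 6.

Least certain steps:

**Step 7 (key step).**
- Risk: ruthenium hydrides formed as the catalyst decays may move the terminal double bond of the allylic ether into conjugation. That would erase C2 or divert closure to a five-membered ring. Closure onto the doubly ortho-flanked styrene may also be slow enough for intermolecular metathesis to compete.
- Fallback (sets out from 1 and 10, returns at 16): the alkene closure is given up and ring C is closed by acylation at C4a.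
  - Phenol 1 is deprotonated with n-BuLi and allylated with 10 under the iridium conditions of step 6, which should give (S)-1-[4-(benzyloxy)-3-methoxyphenyl]allyl 3,4,5-trimethoxyphenyl ether F1.
  - Hydroboration with 9-BBN and oxidation with NaBO3 should give (S)-3-[4-(benzyloxy)-3-methoxyphenyl]-3-(3,4,5-trimethoxyphenoxy)propan-1-ol F2.
  - TEMPO with PhI(OAc)2 in aqueous MeCN should give (S)-3-[4-(benzyloxy)-3-methoxyphenyl]-3-(3,4,5-trimethoxyphenoxy)propanoic acid F3.
  - (CF3CO)2O in CH2Cl2 at 0 °C forms the mixed anhydride, which acylates the ring ortho to the ether oxygen (both ortho positions are equivalent) and gives 16.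
  - This path skips steps 7 to 9, but the C2–O1 bond is exposed to acid during ring closure.

**Step 6.**
- Risk: the iridium catalyst may re-ionise the product ether, which the electron-rich ring B favours. This would erode the enantiomeric purity and let the branched ether drift to the linear isomer; C-allylation of the phenoxide is a minor second risk.
- Fallback (sets out from 6 through its lithium salt 11, returns at 12): C2 is brought in from a resolved alcohol and transferred stereospecifically.
  - Vinylmagnesium bromide adds to 4-(benzyloxy)-3-methoxybenzaldehyde F4 to give racemic 1-[4-(benzyloxy)-3-methoxyphenyl]prop-2-en-1-ol F5.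
  - Candida antarctica lipase B with vinyl acetate is expected to leave (S)-1-[4-(benzyloxy)-3-methoxyphenyl]prop-2-en-1-ol F6 and to convert the R enantiomer into (R)-1-[4-(benzyloxy)-3-methoxyphenyl]allyl acetate F7, which is separated.
  - Methyl chloroformate and pyridine turn the S alcohol into (S)-1-[4-(benzyloxy)-3-methoxyphenyl]allyl methyl carbonate F8.
  - RhCl(PPh3)3 modified with P(OMe)3 in THF at 0 °C couples F8 with 11 at the carbon that carried the carbonate with net retention (two inversions), giving 12.

**Step 8.**
- Risk: the C4 radical may take a second hydrogen atom, so that the alkene is reduced to the flavan, and the doubly activated C2–H bond may autoxidise under O2.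
- Fallback (sets out from 13, returns at 15): ionic Markovnikov hydration in place of the radical one. Hg(OAc)2 in THF/H2O at 0 °C forms the mercurinium ion, which water opens at benzylic C4 to give [(2R)-2-[4-(benzyloxy)-3-methoxyphenyl]-4-hydroxy-5,6,7-trimethoxychroman-3-yl]mercury acetate F9. C2 is spatially unchanged; the descriptor is R only because mercury raises the rank of C3. NaBH4 in aqueous NaOH then removes mercury and gives 15.

**Step 2.**
- Risk: olefination of the phenoxide-deactivated, doubly ortho-substituted aldehyde may be sluggish, and the electron-rich vinylphenol may oligomerise during isolation.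
- Fallback (sets out from 1, returns at 6): the vinyl group is introduced by cross-coupling. N-Bromosuccinimide in MeCN at 0 °C brominates one of the two equivalent ortho positions to give 2-bromo-3,4,5-trimethoxyphenol F10. Suzuki–Miyaura coupling with potassium vinyltrifluoroborate (PdCl2(dppf), Cs2CO3, THF/H2O, 70 °C) then gives 6.

**Step 10.**
- Risk: over-reduction, that is hydrogenolysis of the benzylic C2–O1 bond or reduction of the C4 carbonyl.
- Fallback (sets out from 16, returns at 17): acidolytic benzyl transfer in place of hydrogenolysis. CF3CO2H with pentamethylbenzene as cation scavenger at rt cleaves the aryl benzyl ether without hydrogen or Lewis acid and leaves the C5 methoxy group alone. Contact time is kept short because acid can slowly open ring C. No new isolated compound is formed.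

## Further compounds

F1 | step 7 | (S)-1-[4-(benzyloxy)-3-methoxyphenyl]allyl 3,4,5-trimethoxyphenyl ether | C=C[C@H](Oc1cc(OC)c(OC)c(OC)c1)c1ccc(OCc2ccccc2)c(OC)c1
F2 | step 7 | (S)-3-[4-(benzyloxy)-3-methoxyphenyl]-3-(3,4,5-trimethoxyphenoxy)propan-1-ol | OCC[C@H](Oc1cc(OC)c(OC)c(OC)c1)c1ccc(OCc2ccccc2)c(OC)c1
F3 | step 7 | (S)-3-[4-(benzyloxy)-3-methoxyphenyl]-3-(3,4,5-trimethoxyphenoxy)propanoic acid | OC(=O)C[C@H](Oc1cc(OC)c(OC)c(OC)c1)c1ccc(OCc2ccccc2)c(OC)c1
F4 | step 6 | 4-(benzyloxy)-3-methoxybenzaldehyde | COc1cc(C=O)ccc1OCc1ccccc1
F5 | step 6 | rac-1-[4-(benzyloxy)-3-methoxyphenyl]prop-2-en-1-ol | C=CC(O)c1ccc(OCc2ccccc2)c(OC)c1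
F6 | step 6 | (S)-1-[4-(benzyloxy)-3-methoxyphenyl]prop-2-en-1-ol | C=C[C@H](O)c1ccc(OCc2ccccc2)c(OC)c1
F7 | step 6 | (R)-1-[4-(benzyloxy)-3-methoxyphenyl]allyl acetate | C=C[C@@H](OC(C)=O)c1ccc(OCc2ccccc2)c(OC)c1
F8 | step 6 | (S)-1-[4-(benzyloxy)-3-methoxyphenyl]allyl methyl carbonate | C=C[C@H](OC(=O)OC)c1ccc(OCc2ccccc2)c(OC)c1
F9 | step 8 | [(2R)-2-[4-(benzyloxy)-3-methoxyphenyl]-4-hydroxy-5,6,7-trimethoxychroman-3-yl]mercury acetate | COc1cc([C@@H]2C([Hg]OC(C)=O)C(O)c3c(cc(OC)c(OC)c3OC)O2)ccc1OCc1ccccc1
F10 | step 2 | 2-bromo-3,4,5-trimethoxyphenol | COc1cc(O)c(Br)c(OC)c1OC
F0 | step 10 | none | none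
A1 | alternative 1 | (R)-4-[3-methoxy-4-(pivaloyloxy)phenyl]oxetan-2-one | COc1cc([C@H]2CC(=O)O2)ccc1OC(=O)C(C)(C)C
A2 | alternative 1 | (S)-5,6,7-trimethoxy-2-[3-methoxy-4-(pivaloyloxy)phenyl]chroman-4-one | COc1cc([C@@H]2CC(=O)c3c(cc(OC)c(OC)c3OC)O2)ccc1OC(=O)C(C)(C)C
A3 | alternative 2 | 4-(benzyloxy)-3-methoxybenzaldehyde bis(3,4,5-trimethoxyphenyl) acetal | COc1cc(OC(Oc2cc(OC)c(OC)c(OC)c2)c2ccc(OCc3ccccc3)c(OC)c2)cc(OC)c1OC
A4 | alternative 2 | ethyl vinyl ether | C=COCC
A5 | alternative 2 | (2S,4S)-2-[4-(benzyloxy)-3-methoxyphenyl]-4-ethoxy-5,6,7-trimethoxychroman | COc1cc([C@@H]2C[C@H](OCC)c3c(cc(OC)c(OC)c3OC)O2)ccc1OCc1ccccc1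
A6 | alternative 3 | (1S,3S)-1-[4-(benzyloxy)-3-methoxyphenyl]-3-(2-bromo-4,5,6-trimethoxyphenyl)-3-[(tert-butyldimethylsilyl)oxy]propan-1-ol | COc1cc([C@@H](O)C[C@H](O[Si](C)(C)C(C)(C)C)c2c(Br)cc(OC)c(OC)c2OC)ccc1OCc1ccccc1
A7 | alternative 3 | (2S,4S)-2-[4-(benzyloxy)-3-methoxyphenyl]-4-[(tert-butyldimethylsilyl)oxy]-5,6,7-trimethoxychroman | COc1cc([C@@H]2C[C@H](O[Si](C)(C)C(C)(C)C)c3c(cc(OC)c(OC)c3OC)O2)ccc1OCc1ccccc1
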